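A first-order rate constant is a number per second with no concentration in it, so a flask run by such constants turns the same fraction of its charge in the same time, whatever the charge.

| flask | substrate | remark | time |
|---|---|---|---|
| spring | 9.5 mM | run made earlier |  |
| dawn | 73 mM | run made earlier |  |
| blue | 8.0 mM |  | 2.0 min |
| teal | 12 mM |  | 2.0 min |
| amber | 20 mM |  | 2.0 min |
| green | 30 mM |  | 2.0 min |
| ochre | 50 mM |  | 2.0 min |

| run | time / s | product / % |
|---|---|---|
| spring | 30.0 | 7.5 |
| spring | 60.0 | 10.8 |
| spring | 90.0 | 12.7 |
| spring | 120 | 13.8 |
| dawn | 15.0 | 4.8 |
| dawn | 40.0 | 8.7 |
| dawn | 80.0 | 12.6 |
| dawn | 120 | 14.1 |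

(readings scatter by 0.3 percentage points)

1. amount of product at the end, in percent of the substrate charged for blue, teal, amber, green, ochre, in this order
2. how that number moves from the first to the last of them (hardly changes / falls, then rises / rises, then falls / falls all the way / rises all the way)

- the analysis behind the earlier runs scatters by 0.3 percentage points, standard deviation
- a reading or a percentage of product counts all its forms, free or not
- "hardly changes" means that all values lie within two and a half points (for a concentration: within two and a half percent of the largest)

At 120 s, which is the asked time, spring stands at 13.8 % and dawn at 14.1 %, though dawn's charge is 7.68 times spring's. That reads as 0.0105, and this is the charge exponent: the percent change of the end percentage per percent of charge, an apparent order that first-order behaviour puts at zero.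

My bound from above is dawn's reading plus two scatters, 14.7 %, and my bound from below is spring's reading minus two, 13.2 %. I assume a smooth curve over the charges asked, blue's below spring's included, because two runs show nothing of the middle or of what lies below spring. If the two readings measure one level, pooling them around 14.0 % tightens the bracket to 13.5 % and 14.4 %.

Blue's charge, 8.0 mM, lies below spring's 9.5 mM, so I reckon from spring with the exponent. That gives 13.8 % for blue and 14.0 % for ochre, both inside the bracket. Pushing the two readings two scatters apart raises the exponent to 0.0528, and even that spreads blue and ochre by 1.4 percentage points, within the limit for "hardly changes", so that is the shape I commit to.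

The forecast, inside my bracket, runs from 13.9 % for blue to 14 % for ochre and reads hardly changes, on the ground that “Both the rate constant and the plateau seem independent of concentration”, and its blue figure stands 0.10 points above mine.

Blue gives 14.0 %, ochre gives 14.0 %, and the row reads hardly changes.

    intermediate C ⇌ intermediate D (K = 1.10, k = 5.20 × 10⁻⁴ s⁻¹)
    substrate ⇌ dormant form (K = 0.660, k = 0.0160 s⁻¹)
    substrate → product (k = 0.00400 s⁻¹)
    crystals ⇌ product, rate k4*(cs4 - [product]) while solid is left; crystals form when [product] > cs4 (solubility = 0.410 mM, k = 1.30 s⁻¹)
    substrate → intermediate A (k = 0.0140 s⁻¹)
    substrate ⇌ intermediate B (K = 2.70, k = 0.00550 s⁻¹)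
    intermediate A → intermediate C (k = 0.0120 s⁻¹)

Under that equal figure the crystals differ: at the end ochre holds 13.1 % of its charge as crystals and blue 8.84 %, both counted in the product, and the low solubility of product makes no difference to either end figure. Carried from blue's 14.0 % up to the ochre charge, the exponent 0.0105 gives 14.3 %, and ochre stands at 14.0 %.

(The data are simulated with constants of no real substance; the scatter is artificial.)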